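**Assumption:** the target SMILES has no stereocentres or stereodescriptors, so marchantin H is treated as achiral and no stereocontrol is needed.

## Retrosynthetic overview

1. Marchantin H ⇐ tri-O-methyl ether (BBr3) ⇐ macrocyclic stilbene (H2). The 18-membered ring is closed last, at the B–C bridge, by intramolecular McMurry coupling of a dialdehyde.
2. The dialdehyde ⇐ two diaryl-ether halves of equal size (AB and CD), joined at the A–D bridge by a desilylative Sonogashira coupling, then alkyne saturation.
3. AB half: catechol → guaiacol; SNAr on 4-fluorobenzaldehyde (from 1-bromo-4-fluorobenzene); iodination para to OMe; TMS-acetylene.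
4. CD half: catechol → veratrole → 3-fluoroveratrole → 2-fluoro-3,4-dimethoxybenzaldehyde; SNAr with 3-iodophenol.
5. All four benzene rings come from commercial arenes; the only ring formed is the macrocycle (step 12).

## Route

### AB half

**Step 1**
Reactants: 1, catechol
Product: 2, guaiacol (2-methoxyphenol)
Conditions: MeI (1.0 equiv), K2CO3, acetone, reflux; separate from veratrole and catechol by base extraction/distillation
Reagents that add atoms: iodomethane, CI
Why: Williamson mono-etherification; the monomethyl ether is less acidic than catechol, so controlled stoichiometry favours mono-alkylation.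

**Step 2**
Reactants: 3, 1-bromo-4-fluorobenzene
Product: 4, 4-fluorobenzaldehyde
Conditions: n-BuLi, THF, −78 °C; DMF, −78 °C → rt; aq. NH4Cl
Reagents that add atoms: N,N-dimethylformamide, CN(C)C=O
Why: Br/Li exchange is faster than any attack at C–F, and the aryllithium is formylated by DMF (Bouveault-type formylation).

**Step 3**
Reactants: 2, guaiacol; 4, 4-fluorobenzaldehyde
Product: 5, 4-(2-methoxyphenoxy)benzaldehyde
Conditions: K2CO3, DMF, 120 °C
Reagents that add atoms: none
Why: SNAr (addition–elimination); the para-formyl group activates the C–F bond toward the phenoxide.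

**Step 4**
Reactants: 5, 4-(2-methoxyphenoxy)benzaldehyde
Product: 6, 4-(5-iodo-2-methoxyphenoxy)benzaldehyde
Conditions: NIS (1.05 equiv), TFA (cat.), MeCN, rt
Reagents that add atoms: N-iodosuccinimide, O=C1CCC(=O)N1I
Why: Electrophilic aromatic iodination; the formyl ring is deactivated, and on the other ring OMe is a much stronger para-director than the oxygen shared with the electron-poor formylphenyl group, so iodine enters para to OMe.

**Step 5**
Reactants: 6, 4-(5-iodo-2-methoxyphenoxy)benzaldehyde; 7, ethynyltrimethylsilane
Product: 8, 4-{2-methoxy-5-[(trimethylsilyl)ethynyl]phenoxy}benzaldehyde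
Conditions: PdCl2(PPh3)2 (2 mol%), CuI (4 mol%), Et3N/THF, rt → 40 °C
Reagents that add atoms: none
Why: Sonogashira coupling of an aryl iodide proceeds under mild conditions that leave the aldehyde untouched.

### CD half

**Step 6**
Reactants: 1, catechol
Product: 9, veratrole (1,2-dimethoxybenzene)
Conditions: MeI (2.5 equiv), K2CO3, DMF, rt
Reagents that add atoms: iodomethane, CI
Why: Exhaustive Williamson etherification.

**Step 7**
Reactants: 9, veratrole
Product: 10, 1-fluoro-2,3-dimethoxybenzene (3-fluoroveratrole)
Conditions: n-BuLi, TMEDA, Et2O, 0 °C → rt; then NFSI, THF, −78 °C → rt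
Reagents that add atoms: N-fluorobenzenesulfonimide, O=S(=O)(c1ccccc1)N(F)S(=O)(=O)c1ccccc1
Why: Directed ortho-metalation of veratrole gives the 3-lithio species, which is trapped by an electrophilic N–F reagent (electrophilic fluorination).

**Step 8**
Reactants: 10, 1-fluoro-2,3-dimethoxybenzene
Product: 11, 2-fluoro-3,4-dimethoxybenzaldehyde
Conditions: n-BuLi, THF, −78 °C; DMF, −78 °C → rt; aq. HCl work-up
Reagents that add atoms: N,N-dimethylformamide, CN(C)C=O
Why: Directed ortho-metalation; fluorine is the stronger acidifying director, so kinetic lithiation occurs ortho to F (kept at −78 °C to avoid benzyne), then formylation with DMF.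

**Step 9**
Reactants: 11, 2-fluoro-3,4-dimethoxybenzaldehyde; 12, 3-iodophenol
Product: 13, 2-(3-iodophenoxy)-3,4-dimethoxybenzaldehyde
Conditions: K2CO3, DMAc, 130 °C (Cs2CO3, DMSO if sluggish)
Reagents that add atoms: none
Why: SNAr; the ortho-formyl group activates the C–F bond, and the aryl iodide is inert in the absence of a metal.

### Fragment union and endgame

**Step 10**
Reactants: 8, TMS-alkyne aldehyde (AB half); 13, iodo aldehyde (CD half)
Product: 14, 2-(3-{[3-(4-formylphenoxy)-4-methoxyphenyl]ethynyl}phenoxy)-3,4-dimethoxybenzaldehyde (rings A and D linked by C≡C)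
Conditions: PdCl2(PPh3)2 (3 mol%), CuI (5 mol%), CsF (2 equiv), Et3N, DMF/H2O, 60 °C, degassed
Reagents that add atoms: none
Why: Sonogashira coupling with in situ fluoride desilylation (sila-Sonogashira); the terminal alkyne is released slowly, which suppresses Glaser homocoupling, and both aldehydes are tolerated.

**Step 11**
Reactants: 14, diarylalkyne dialdehyde
Product: 15, 2-(3-{2-[3-(4-formylphenoxy)-4-methoxyphenyl]ethyl}phenoxy)-3,4-dimethoxybenzaldehyde
Conditions: H2 (1 atm), 10% Pd/C, Ph2S (cat.), EtOAc, rt
Reagents that add atoms: none
Why: Chemoselective catalytic hydrogenation; sulfide-poisoned Pd/C saturates the alkyne to the flexible CH2CH2 bridge while leaving aromatic aldehydes and aryl ethers intact.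

**Step 12**
Reactants: 15, bibenzyl dialdehyde
Product: 16, tri-O-methyl-dehydromarchantin H (18-membered macrocycle with CH=CH between rings B and C; Z/E not defined, both converge in step 13)
Conditions: TiCl4, Zn, pyridine, THF, reflux; syringe-pump addition of 15 over 24 h (final ca. 2 mM)
Reagents that add atoms: none
Why: Intramolecular McMurry reductive carbonyl coupling under high dilution; low-valent titanium deoxygenates the two aldehydes to the alkene and does not touch the ethers.

**Step 13**
Reactants: 16, macrocyclic stilbene
Product: 17, tri-O-methylmarchantin H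
Conditions: H2 (1 atm), 10% Pd/C, EtOAc, rt
Reagents that add atoms: none
Why: Catalytic hydrogenation of the stilbene double bond; there are no benzyl or halide groups to lose.

**Step 14**
Reactants: 17, tri-O-methylmarchantin H
Product: 18, marchantin H
Conditions: BBr3 (8 equiv), CH2Cl2, −78 °C → rt; then MeOH/H2O, work-up under Ar
Reagents that add atoms: none
Why: Lewis-acid cleavage of the three aryl methyl ethers (BBr3 demethylation); diaryl ethers are not cleaved under these conditions.

## Compound list

1 | catechol | Oc1ccccc1O | starting material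
2 | guaiacol (2-methoxyphenol) | COc1ccccc1O | intermediate
3 | 1-bromo-4-fluorobenzene | Fc1ccc(Br)cc1 | starting material
4 | 4-fluorobenzaldehyde | O=Cc1ccc(F)cc1 | intermediate
5 | 4-(2-methoxyphenoxy)benzaldehyde | COc1ccccc1Oc1ccc(C=O)cc1 | intermediate
6 | 4-(5-iodo-2-methoxyphenoxy)benzaldehyde | COc1ccc(I)cc1Oc1ccc(C=O)cc1 | intermediate
7 | ethynyltrimethylsilane | C#C[Si](C)(C)C | starting material
8 | 4-{2-methoxy-5-[(trimethylsilyl)ethynyl]phenoxy}benzaldehyde | COc1ccc(C#C[Si](C)(C)C)cc1Oc1ccc(C=O)cc1 | intermediate
9 | veratrole (1,2-dimethoxybenzene) | COc1ccccc1OC | intermediate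
10 | 1-fluoro-2,3-dimethoxybenzene | COc1cccc(F)c1OC | intermediate
11 | 2-fluoro-3,4-dimethoxybenzaldehyde | COc1ccc(C=O)c(F)c1OC | intermediate
12 | 3-iodophenol | Oc1cccc(I)c1 | starting material
13 | 2-(3-iodophenoxy)-3,4-dimethoxybenzaldehyde | COc1ccc(C=O)c(Oc2cccc(I)c2)c1OC | intermediate
14 | diarylalkyne dialdehyde | COc1ccc(C#Cc2cccc(Oc3c(C=O)ccc(OC)c3OC)c2)cc1Oc1ccc(C=O)cc1 | intermediate
15 | bibenzyl dialdehyde | COc1ccc(CCc2cccc(Oc3c(C=O)ccc(OC)c3OC)c2)cc1Oc1ccc(C=O)cc1 | intermediate
16 | tri-O-methyl-dehydromarchantin H (macrocyclic stilbene) | COc1ccc2cc1Oc1ccc(cc1)C=Cc1ccc(OC)c(OC)c1Oc1cccc(c1)CC2 | intermediate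
17 | tri-O-methylmarchantin H | COc1ccc2cc1Oc1ccc(cc1)CCc1ccc(OC)c(OC)c1Oc1cccc(c1)CC2 | intermediate
18 | marchantin H | Oc1ccc2cc1Oc1ccc(cc1)CCc1ccc(O)c(O)c1Oc1cccc(c1)CC2 | target

## Summary

**Total step count:** 14

**Longest linear sequence:** 9 steps (1, 3, 4, 5, 10–14; the other arm, 6–9 then 10–14, is also 9).

**Steps most likely to fail, with fallbacks:**

1. **Step 12, McMurry macrocyclization** (oligomers or pinacol instead of the 18-membered ring). Fallback: reduce 15 to the diol (NaBH4), convert to the bis(benzyl bromide) (PBr3) and close the ring by intramolecular Wurtz-type coupling (Na, tetraphenylethylene, THF, high dilution). This gives 17 directly by C(sp3)–C(sp3) bond formation.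

2. **Step 9, SNAr on a hindered fluoride that is deactivated by the 4-OMe group.** Fallback: invert the polarity. Make 2-hydroxy-3,4-dimethoxybenzaldehyde from veratrole (ortho-lithiation/B(OMe)3/H2O2 to 2,3-dimethoxyphenol, then MgCl2/Et3N/paraformaldehyde ortho-formylation). O-arylate it metal-free with a (3-bromophenyl)(2,4,6-trimethoxyphenyl)iodonium salt, and carry the aryl bromide into the Sonogashira union.

3. **Step 11, alkyne saturation in the presence of two aryl aldehydes** (over-reduction to benzyl alcohols or methyl groups). Fallback: change the protecting-group strategy. Convert 8 and 13 to their 1,3-dioxolanes before the union, hydrogenate the coupled alkyne with unpoisoned Pd/C, and release both aldehydes with aqueous acid just before the McMurry step.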